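**Plan**

- Retrosynthetic cuts, in order: O1–C6 of the oxane (reductive etherification of a δ-silyloxy ketone); the aryl–CH2 bond of the arylethyl arm (arylation of a ketone homoenolate); the two cyclopropane bonds made on the ester carbon that becomes C6 (Kulinkovich); C2–C3 (vinylogous aldol on protected vanillin).
- Forward: the chain grows from the vanillin end (C2 to C6), the second guaiacyl ring is then joined at its ipso carbon, and the oxane, the only ring made, closes last before deprotection.
- Stereochemistry: C2 from a catalytic asymmetric vinylogous Mukaiyama aldol; C4 from a 1,3-syn (Narasaka–Prasad) reduction; C6 from axial hydride delivery to the cyclic oxocarbenium ion (2,6-cis, 4-O axial).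
- Enabling feature: ring carbon C6 (bonded to O1) lies two CH2 groups from the ipso carbon of the 4-hydroxy-3-methoxyphenyl ring. At the ketone level of C6 the arm is therefore a β-aryl ketone, the retron of aryl halide plus ketone homoenolate (a 1-substituted cyclopropanol). The ketone released is 1,5 to the benzylic C2–O, so the same carbonyl closes the ring.

Key step: step 7

Assumption: in step 2 the (S)-BINOL–titanium catalyst is taken to add the dienolate to the Si face of the aryl aldehyde, the sense usual for aryl aldehydes with this catalyst type; all later descriptors follow from that.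

**Step 1**
Reactants: 1 vanillin (4-hydroxy-3-methoxybenzaldehyde)
Product: 2 3-methoxy-4-(triisopropylsilyloxy)benzaldehyde
Conditions: TIPSCl, imidazole, DMF, rt
Reagents that add atoms: triisopropylsilyl chloride, CC(C)[Si](Cl)(C(C)C)C(C)C
Why: Routine silyl ether formation on a phenol; the bulky TIPS ether should resist the Grignard, alkoxide and carbonate conditions ahead and fall with the other silyl groups in the last step.

**Step 2**
Reactants: 2 3-methoxy-4-(triisopropylsilyloxy)benzaldehyde; 3 1-methoxy-1,3-bis(trimethylsilyloxy)buta-1,3-diene (Chan's diene)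
Product: 5 methyl (5S)-5-hydroxy-5-[3-methoxy-4-(triisopropylsilyloxy)phenyl]-3-oxopentanoate, via bis-trimethylsilyl aldol adduct 4 (not isolated)
Conditions: Ti(OiPr)4 (10 mol %), (S)-BINOL (10 mol %), 4 Å MS, THF, −78 °C → rt; then TFA, THF, 0 °C
Reagents that add atoms: none
Why: Catalytic enantioselective vinylogous Mukaiyama aldol addition, in which the terminal carbon of the silyl dienolate adds to the Si face of the Ti–BINOL-bound aldehyde, so the benzylic carbinol is set as (S) by catalyst control and acid then removes the trimethylsilyl groups.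

**Step 3**
Reactants: 5 methyl (5S)-5-hydroxy-5-[3-methoxy-4-(triisopropylsilyloxy)phenyl]-3-oxopentanoate
Product: 7 methyl (3R,5S)-3,5-dihydroxy-5-[3-methoxy-4-(triisopropylsilyloxy)phenyl]pentanoate, via diethylboron chelate 6 (not isolated)
Conditions: Et2BOMe, THF/MeOH (4:1), −78 °C; NaBH4; AcOH quench, MeOH co-evaporation
Reagents that add atoms: none
Why: Narasaka–Prasad reduction, in which the six-membered boron chelate holds the β-hydroxy ketone in a half-chair with the aryl-bearing carbon substituent pseudoequatorial and external axial hydride delivery should give the 1,3-syn diol, so the new C3 carbinol (R) is set by 1,3-induction from C5.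

**Step 4**
Reactants: 7 methyl (3R,5S)-3,5-dihydroxy-5-[3-methoxy-4-(triisopropylsilyloxy)phenyl]pentanoate
Product: 8 methyl (3R,5S)-3,5-bis(tert-butyldimethylsilyloxy)-5-[3-methoxy-4-(triisopropylsilyloxy)phenyl]pentanoate
Conditions: TBSOTf, 2,6-lutidine, CH2Cl2, −78 → 0 °C
Reagents that add atoms: tert-butyldimethylsilyl trifluoromethanesulfonate, CC(C)(C)[Si](C)(C)OS(=O)(=O)C(F)(F)F
Why: Standard silylation of two secondary alcohols with a silyl triflate and a hindered base, which blocks lactonisation and leaves the cyclopropanol of step 5 as the only free hydroxyl for the key step.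

**Step 5**
Reactants: 8 methyl (3R,5S)-3,5-bis(tert-butyldimethylsilyloxy)-5-[3-methoxy-4-(triisopropylsilyloxy)phenyl]pentanoate
Product: 9 1-{(2R,4S)-2,4-bis(tert-butyldimethylsilyloxy)-4-[3-methoxy-4-(triisopropylsilyloxy)phenyl]butyl}cyclopropan-1-ol
Conditions: EtMgBr (3 equiv, slow addition), Ti(OiPr)4 (20 mol %), THF, 0 °C → rt; aq. NH4Cl
Reagents that add atoms: ethylmagnesium bromide, CC[Mg]Br
Why: Kulinkovich cyclopropanation, in which the titanacyclopropane formed from EtMgBr and Ti(OiPr)4 acts as a 1,2-dicarbanion toward the ester and turns its carbonyl carbon into the carbinol carbon of a 1-substituted cyclopropanol, with the silyl ethers and both stereocentres untouched.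

**Step 6**
Reactants: 10 4-bromo-2-methoxyphenol
Product: 11 (4-bromo-2-methoxyphenoxy)triisopropylsilane
Conditions: TIPSCl, imidazole, DMF, rt
Reagents that add atoms: triisopropylsilyl chloride, CC(C)[Si](Cl)(C(C)C)C(C)C
Why: Routine phenol silylation that gives the aryl bromide partner a protecting group matched to that of the other arene.

**Step 7**
Reactants: 9 1-{(2R,4S)-2,4-bis(tert-butyldimethylsilyloxy)-4-[3-methoxy-4-(triisopropylsilyloxy)phenyl]butyl}cyclopropan-1-ol; 11 (4-bromo-2-methoxyphenoxy)triisopropylsilane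
Product: 13 (5R,7S)-5,7-bis(tert-butyldimethylsilyloxy)-1,7-bis[3-methoxy-4-(triisopropylsilyloxy)phenyl]heptan-3-one, via arylpalladium homoenolate 12 (not isolated)
Conditions: Pd(OAc)2 (5 mol %), XPhos (10 mol %), Cs2CO3, toluene, 80 °C
Reagents that add atoms: none
Why: Oxidative addition of 11 to Pd(0)–XPhos, exchange of bromide for the caesium cyclopropanolate of 9, strain-driven β-carbon elimination to the arylpalladium homoenolate 12 and C(sp2)–C(sp3) reductive elimination form the aryl–CH2 bond and in the same event release the C3 ketone, which lies 1,5 to the benzylic silyloxy group. The closest known reaction type is the palladium-catalysed ring-opening cross-coupling of cyclopropanols (ketone homoenolates) with aryl halides to give β-aryl ketones. No ring is closed (the three-membered ring is opened) and no stereocentre is formed; the two silyloxy stereocentres are not involved and neither is α to the new carbonyl. The step needs reductive elimination to outrun β-hydride elimination from 12 (which would give the vinyl ketone), and the bulky biaryl phosphine is chosen for that. Regioselectivity of ring opening is not an issue because the two CH2 groups of the 1-monosubstituted cyclopropanol are equivalent. Chemoselectivity rests on the substrate having a single free hydroxyl (the cyclopropanol) and the partner a single C–Br bond, all other oxygens being silylated.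

**Step 8**
Reactants: 13 (5R,7S)-5,7-bis(tert-butyldimethylsilyloxy)-1,7-bis[3-methoxy-4-(triisopropylsilyloxy)phenyl]heptan-3-one
Product: 15 (2S,4S,6S)-4-(tert-butyldimethylsilyloxy)-2-[3-methoxy-4-(triisopropylsilyloxy)phenyl]-6-{2-[3-methoxy-4-(triisopropylsilyloxy)phenyl]ethyl}oxane, via cyclic oxocarbenium ion 14 (not isolated)
Conditions: BiBr3 (10 mol %), Et3SiH, MeCN/CH2Cl2, 0 °C → rt
Reagents that add atoms: none
Why: Reductive etherification of a δ-silyloxy ketone, in which 6-exo-trig attack of the benzylic silyl ether oxygen on the activated ketone and loss of disiloxane give the oxocarbenium ion 14, whose half-chair carries the C2 aryl group pseudoequatorial and the C4 silyloxy group pseudoaxial and should accept hydride axially at C6, placing the side chain cis to the aryl group and trans to the silyloxy group (6S).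

**Step 9**
Reactants: 15 (2S,4S,6S)-4-(tert-butyldimethylsilyloxy)-2-[3-methoxy-4-(triisopropylsilyloxy)phenyl]-6-{2-[3-methoxy-4-(triisopropylsilyloxy)phenyl]ethyl}oxane
Product: 16 (2S,4S,6S)-2-(4-hydroxy-3-methoxyphenyl)-6-[2-(4-hydroxy-3-methoxyphenyl)ethyl]oxan-4-ol
Conditions: TBAF, AcOH, THF, rt → 40 °C
Reagents that add atoms: none
Why: Fluoride-mediated global desilylation of the two aryl TIPS ethers and the secondary TBS ether, buffered with acetic acid so that no phenoxide is present to open the benzylic ether, with no stereocentre affected.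

**Compound list**

1 | vanillin (4-hydroxy-3-methoxybenzaldehyde) | COc1cc(C=O)ccc1O | starting material
2 | 3-methoxy-4-(triisopropylsilyloxy)benzaldehyde | COc1cc(C=O)ccc1O[Si](C(C)C)(C(C)C)C(C)C | intermediate
3 | 1-methoxy-1,3-bis(trimethylsilyloxy)buta-1,3-diene (Chan's diene, alkene geometry as supplied) | COC(O[Si](C)(C)C)=CC(=C)O[Si](C)(C)C | starting material
4 | methyl (5S)-5-[3-methoxy-4-(triisopropylsilyloxy)phenyl]-3,5-bis(trimethylsilyloxy)pent-2-enoate (bis-trimethylsilyl aldol adduct, alkene geometry not defined) | COC(=O)C=C(O[Si](C)(C)C)C[C@H](O[Si](C)(C)C)c1ccc(O[Si](C(C)C)(C(C)C)C(C)C)c(OC)c1 | intermediate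
5 | methyl (5S)-5-hydroxy-5-[3-methoxy-4-(triisopropylsilyloxy)phenyl]-3-oxopentanoate | COC(=O)CC(=O)C[C@H](O)c1ccc(O[Si](C(C)C)(C(C)C)C(C)C)c(OC)c1 | intermediate
6 | diethylboron chelate of 5 (six-membered ring B–O5–C5–C4–C3=O→B) | CC[B-]1(CC)O[C@H](c2ccc(O[Si](C(C)C)(C(C)C)C(C)C)c(OC)c2)CC(CC(=O)OC)=[O+]1 | intermediate
7 | methyl (3R,5S)-3,5-dihydroxy-5-[3-methoxy-4-(triisopropylsilyloxy)phenyl]pentanoate | COC(=O)C[C@H](O)C[C@H](O)c1ccc(O[Si](C(C)C)(C(C)C)C(C)C)c(OC)c1 | intermediate
8 | methyl (3R,5S)-3,5-bis(tert-butyldimethylsilyloxy)-5-[3-methoxy-4-(triisopropylsilyloxy)phenyl]pentanoate | COC(=O)C[C@H](O[Si](C)(C)C(C)(C)C)C[C@H](O[Si](C)(C)C(C)(C)C)c1ccc(O[Si](C(C)C)(C(C)C)C(C)C)c(OC)c1 | intermediate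
9 | 1-{(2R,4S)-2,4-bis(tert-butyldimethylsilyloxy)-4-[3-methoxy-4-(triisopropylsilyloxy)phenyl]butyl}cyclopropan-1-ol | OC1(C[C@H](O[Si](C)(C)C(C)(C)C)C[C@H](O[Si](C)(C)C(C)(C)C)c2ccc(O[Si](C(C)C)(C(C)C)C(C)C)c(OC)c2)CC1 | intermediate
10 | 4-bromo-2-methoxyphenol | COc1cc(Br)ccc1O | starting material
11 | (4-bromo-2-methoxyphenoxy)triisopropylsilane | COc1cc(Br)ccc1O[Si](C(C)C)(C(C)C)C(C)C | intermediate
12 | arylpalladium(II) homoenolate, aryl–Pd–CH2CH2C(=O)R (phosphine ligand omitted) | COc1cc([Pd]CCC(=O)C[C@H](O[Si](C)(C)C(C)(C)C)C[C@H](O[Si](C)(C)C(C)(C)C)c2ccc(O[Si](C(C)C)(C(C)C)C(C)C)c(OC)c2)ccc1O[Si](C(C)C)(C(C)C)C(C)C | intermediate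
13 | (5R,7S)-5,7-bis(tert-butyldimethylsilyloxy)-1,7-bis[3-methoxy-4-(triisopropylsilyloxy)phenyl]heptan-3-one | COc1cc(CCC(=O)C[C@H](O[Si](C)(C)C(C)(C)C)C[C@H](O[Si](C)(C)C(C)(C)C)c2ccc(O[Si](C(C)C)(C(C)C)C(C)C)c(OC)c2)ccc1O[Si](C(C)C)(C(C)C)C(C)C | intermediate
14 | cyclic oxocarbenium ion (3,4-dihydro-2H-pyran-1-ium with C2 aryl and C4 silyloxy groups, bromide counter-ion) | COc1cc(CCC2=[O+][C@H](c3ccc(O[Si](C(C)C)(C(C)C)C(C)C)c(OC)c3)C[C@@H](O[Si](C)(C)C(C)(C)C)C2)ccc1O[Si](C(C)C)(C(C)C)C(C)C.[Br-] | intermediate
15 | (2S,4S,6S)-4-(tert-butyldimethylsilyloxy)-2-[3-methoxy-4-(triisopropylsilyloxy)phenyl]-6-{2-[3-methoxy-4-(triisopropylsilyloxy)phenyl]ethyl}oxane | COc1cc(CC[C@H]2C[C@H](O[Si](C)(C)C(C)(C)C)C[C@@H](c3ccc(O[Si](C(C)C)(C(C)C)C(C)C)c(OC)c3)O2)ccc1O[Si](C(C)C)(C(C)C)C(C)C | intermediate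
16 | (2S,4S,6S)-2-(4-hydroxy-3-methoxyphenyl)-6-[2-(4-hydroxy-3-methoxyphenyl)ethyl]oxan-4-ol | COc1cc(CC[C@H]2C[C@H](O)C[C@@H](c3ccc(O)c(OC)c3)O2)ccc1O | target

**Count**

Total steps: 9. Longest linear sequence: 8 (steps 1–5, 7, 8, 9).

**Steps most likely to fail, with fallbacks**

Step 7. The palladium homoenolate may undergo β-hydride elimination to the vinyl ketone, the cyclopropanol may isomerise to the ethyl ketone under base before it reaches palladium, or the β-silyloxy ketone product may lose silanol under carbonate. The fallback sets out from 8 and returns at 13, replacing the homoenolate by a Heck reaction with hydride shift. DIBAL-H (CH2Cl2, −78 °C) should reduce the ester to (3R,5S)-3,5-bis(tert-butyldimethylsilyloxy)-5-[3-methoxy-4-(triisopropylsilyloxy)phenyl]pentanal F1. Vinylmagnesium bromide (THF, −78 °C) should then give 5,7-bis(tert-butyldimethylsilyloxy)-7-[3-methoxy-4-(triisopropylsilyloxy)phenyl]hept-1-en-3-ol F2, with C5 and C7 as in 8 and C3 as a mixture of epimers, which does not matter. Heck arylation of F2 with 11 (Pd(OAc)2, Bu4NCl, NaHCO3, DMF, 90 °C) places the aryl group on the terminal alkene carbon; β-hydride elimination toward the carbinol and enol–keto tautomerism should then give 13 under a much weaker base.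

Step 8. The benzylic C–O bond next to the electron-rich arene may ionise under the acidic reducing conditions, leading to deoxygenation or loss of configuration, or hydride delivery may lose facial selectivity. The fallback sets out from 13 and returns at 16, and uses the benzylic ionisation as the ring-closing event. Removal of all four silyl groups (TBAF, AcOH, THF) should give (5R,7S)-5,7-dihydroxy-1,7-bis(4-hydroxy-3-methoxyphenyl)heptan-3-one F3. Narasaka–Prasad reduction (Et2BOMe, NaBH4, THF/MeOH, −78 °C), directed by the free C5 hydroxyl, should give the all-syn (1S,3S,5S)-1,7-bis(4-hydroxy-3-methoxyphenyl)heptane-1,3,5-triol F4. A catalytic Brønsted acid (PPTS, MeCN, rt, dilute) then ionises the 4-hydroxybenzylic alcohol, and the C5 hydroxyl captures the cation in a six-membered ring closure under thermodynamic control. With C3 and C5 fixed, the diequatorial 2,6-cis oxane with axial 4-OH, which is 16, is the expected product.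

Step 2. Turnover or enantioselectivity may be low with an electron-rich, oxygen-substituted benzaldehyde. The fallback sets out from 2 and returns at 5, setting the carbinol by asymmetric hydrogenation instead. Roskamp homologation of 2 with ethyl diazoacetate (SnCl2 cat., CH2Cl2) should give ethyl 3-[3-methoxy-4-(triisopropylsilyloxy)phenyl]-3-oxopropanoate F5. Noyori hydrogenation (H2, RuCl2[(R)-BINAP], EtOH) should give ethyl (3S)-3-hydroxy-3-[3-methoxy-4-(triisopropylsilyloxy)phenyl]propanoate F6; the (R)-ligand delivers hydrogen in the sense that gives (R)-3-hydroxybutanoate, which is the (S) descriptor for an aryl ketone. Claisen condensation of F6 with excess lithium enolate of methyl acetate (LDA, THF, −78 → −20 °C) should then give 5.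

**Further compounds**

F1 | step 7 | (3R,5S)-3,5-bis(tert-butyldimethylsilyloxy)-5-[3-methoxy-4-(triisopropylsilyloxy)phenyl]pentanal | O=CC[C@H](O[Si](C)(C)C(C)(C)C)C[C@H](O[Si](C)(C)C(C)(C)C)c1ccc(O[Si](C(C)C)(C(C)C)C(C)C)c(OC)c1
F2 | step 7 | 5,7-bis(tert-butyldimethylsilyloxy)-7-[3-methoxy-4-(triisopropylsilyloxy)phenyl]hept-1-en-3-ol (C5 and C7 as in 8, C3 epimers) | C=CC(O)C[C@H](O[Si](C)(C)C(C)(C)C)C[C@H](O[Si](C)(C)C(C)(C)C)c1ccc(O[Si](C(C)C)(C(C)C)C(C)C)c(OC)c1
F3 | step 8 | (5R,7S)-5,7-dihydroxy-1,7-bis(4-hydroxy-3-methoxyphenyl)heptan-3-one | COc1cc(CCC(=O)C[C@H](O)C[C@H](O)c2ccc(O)c(OC)c2)ccc1O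
F4 | step 8 | (1S,3S,5S)-1,7-bis(4-hydroxy-3-methoxyphenyl)heptane-1,3,5-triol | COc1cc(CC[C@H](O)C[C@H](O)C[C@H](O)c2ccc(O)c(OC)c2)ccc1O
F5 | step 2 | ethyl 3-[3-methoxy-4-(triisopropylsilyloxy)phenyl]-3-oxopropanoate | CCOC(=O)CC(=O)c1ccc(O[Si](C(C)C)(C(C)C)C(C)C)c(OC)c1
F6 | step 2 | ethyl (3S)-3-hydroxy-3-[3-methoxy-4-(triisopropylsilyloxy)phenyl]propanoate | CCOC(=O)C[C@H](O)c1ccc(O[Si](C(C)C)(C(C)C)C(C)C)c(OC)c1
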